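## Analysis of the target

The target 20 (CNP0210944.0) is a diaryl ether of two hexasubstituted benzene rings. Ring A (C1 CO2CH3, C2 CH3, C3 O-aryl, C4 OH, C5 CH3, C6 OH) is the skeleton of methyl 2,4-dihydroxy-3,6-dimethylbenzoate with one more oxygen at its only free position, and ring B (C1' ether O, C2' CHO, C3' OH, C4' Cl, C5' CH3, C6' CO2H) carries six different substituents. There is no stereocentre; the ether axis has four ortho substituents (C2 CH3, C4 OH, C2' CHO, C6' CO2H) but no configuration is specified. The sensitive groups are the C2'/C3' salicylaldehyde unit, the aryl chloride (which argues against hydrogenolysis at the end), three phenols, and a free acid at C6' that must be kept distinct from the methyl ester at C1. The synthesis is hard for two reasons: the ether oxygen is flanked by two ortho substituents on each side, so joining two finished rings by an Ullmann or SNAr coupling is unattractive, and the substitution pattern of ring B cannot be written reliably by successive electrophilic substitutions. The strategy rests on ring B. C5' and C6' carry methyl and carboxyl side by side, which are the two carbons of a but-2-ynoate. C1', C2', C3' and C4', with O, H, O and Cl, are C6, C5, C4 and C3 of a 2-pyranone that bears ring A as a 6-aryloxy group, an alkoxy group at C4 and chlorine at C3.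

## Retrosynthetic reasoning

**20 to 19.** The last operation removes benzyl groups only: the three phenolic O–benzyl bonds and the O–benzyl bond of the ring B ester of 19 are cut together. This is where the two carboxyl groups are told apart, since ring A keeps its methyl ester from the start and ring B carries a benzyl ester. Benzyl is used at all four positions because it survives a hot cycloaddition and can be removed by a Lewis acid with a cation trap, without hydrogenolysis.

**19 to 17.** The C2'–CHO bond is cut next. In 17, C2' is the only aromatic C–H on either core ring, lies between the ether oxygens at C1' and C3' and is para to the C5' methyl, so an electrophilic formylation has one place to go. Leaving the aldehyde out of the ring-forming step keeps an electron-withdrawing, heat-sensitive group off the diene.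

**17 to 13 and 15.** Ring B is opened at C4'–C5' and C6'–C1'. This returns the C5'/C6' pair to the alkyne carbons of benzyl but-2-ynoate 15 and C1'–C4' to C6–C3 of the aryloxy pyranone 13. The forward reaction must join pyranone C3 to the methyl-bearing alkyne carbon and pyranone C6 to the ester-bearing one, then expel the O1–C2 lactone bridge so that the ring aromatizes. The gain is large: five of the six substituents of ring B are placed by connectivity, the chlorine included, and the crowded ether bond already exists before ring B does. Other cuts through ring B would leave either the chlorine or the ether to be introduced on a finished arene.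

**13 to 12 and 6.** The C6–O bond of the pyranone is cut, giving dichloropyranone 12 and the ring A phenol 6. In the forward sense the hindered phenoxide of 6 attacks a vinylogous acid chloride carbon that has no substituent beside it on the pyranone side, so the crowded diaryl ether is reduced to an addition–elimination.

**12 back to 7.** The O-benzyl group of 12 leads back to hydroxypyranone 11, and the C3 chlorine to 10, where C3 is the one nucleophilic carbon between the lactone carbonyl and the enol. Chlorinating at this stage, before the aryloxy group would activate C5, settles the position of the halogen. Compound 10 comes from acid chloride 8 by loss of the extra carboxyl carbon, and 8 is the self-condensation product of two molecules of malonyl dichloride 7, which supply all six of its carbons.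

**6 back to 1.** The C5–O bond of ring A is traced to a C5–CHO bond through an aryl migration to oxygen (aldehyde 4), and the formyl group to the single free position of atraric acid 1 (aldehyde 3). Both phenols are benzylated between these two operations so that only the new hydroxyl of 6 is free.

**15 to 14.** The ester C–O bond of 15 is cut to but-2-ynoic acid 14.

## Alternatives that were turned down

**Alternative 1:** Ring A is disconnected at C4–C5, C1–C6 and C3–C4, as in a vinylketene–alkyne benzannulation. In the forward sense a diazo β-keto ester, whose vinyl group already carries ring B as an aryloxy substituent, is irradiated. Wolff shift of that vinyl group makes C1–C2, the vinylketene adds to an electron-rich silyloxyalkyne, the cyclobutenone opens, and a six-electron closure gives A1 with C4–OH free and C6–O silylated. In its favour, one step writes a hexasubstituted arene with every position fixed by the connectivity of the partners, the two ring A phenols come out differentiated, and no high temperature is needed. On regiochemical certainty and mildness it is stronger than the chosen route. Against it, the benzannulation is spent on the one ring that can be bought as 1. Ring B must still be made separately as a pentasubstituted chlorinated salicylate and attached to a trisubstituted enol ether of defined geometry. A 2-diazo-1,3-dicarbonyl is the reluctant class for Wolff rearrangement and gives an ester-substituted ketene prone to dimerize, and the aryl chloride must survive UV light. The chosen route builds the ring that is not available, places the chlorine before that ring exists, and is shorter.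

**Alternative 2:** Ring B is disconnected at C1'–C2' and C5'–C6'. A highly nucleophilic 1,3-dioxygenated pentadiene adds to the aryloxypropiolate ester of ring A, and the adduct aromatizes by loss of the C5' alkoxy group with a C2' hydrogen, giving A2. This shares the convergent logic of the chosen route (ring A from 1, ring B grown on its oxygen), and the diene is far more reactive than a pyranone, so the ring-forming step would run well below the temperature that 13 needs. On that point it is stronger. Against it, the dienophile is a push–pull ynol ether whose donor oxygen sits on the carbon that must be attacked, and it is hard to make and keep on a di-ortho-substituted phenol. A2 also lacks both the chlorine and the formyl group. C2' and C4' are both ortho to the same phenol, so chlorination would have to choose C4' over C2' with nothing in A2 to enforce it. The chosen route has C4'–Cl fixed by the pyranone and leaves one open position for one substitution.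

**Alternative 3:** Ring A is disconnected at C1–C2 as a biomimetic aldol of a linear triketo ester. The chain carries methyl at the future C5 and the ring B aryloxy group at the future C3, with the terminal ketone masked as a ketal. Unmasking, base-mediated aldol closure, dehydration and enolization give the resorcinol A3 directly. It runs under mild conditions, needs no heat, and delivers the ring A phenols free, so it saves the benzyl ethers on ring A; there it is as good as or better than the chosen route. Against it, it again constructs the purchasable ring and needs the same separately made ring B phenol as alternative 1. That phenol would have to be alkylated at a hindered α-keto carbon. The poly-β-carbonyl chain has three different acidic sites and can close by Claisen-type acylation, cyclize through oxygen to a pyranone, or lose aryloxide. The chosen route puts its risk into one thermal step on stable, isolable partners.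

Key step: step 10

Assumption (remark on the chemistry): the target carries no stereodescriptor, so the ether axis with its four ortho substituents is treated as configurationally unassigned and no control of axial chirality is planned.

## Route

Step 1
Reactants: 1 atraric acid (methyl 2,4-dihydroxy-3,6-dimethylbenzoate)
Product: 3 methyl 5-formyl-2,4-dihydroxy-3,6-dimethylbenzoate, via α-chloro ether 2 (not isolated)
Conditions: Cl2CHOMe, TiCl4, CH2Cl2, 0 → 25 °C; then H2O
Reagents that add atoms: dichloromethyl methyl ether, COC(Cl)Cl; water, O
Why: Rieche formylation (Friedel–Crafts attack by the chloro(methoxy)methyl cation, then hydrolysis of the α-chloro ether); C5 is the only unsubstituted position of 1 and is ortho to the 4-OH and para to the 2-OH, so there is no regiochemical choice.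

Step 2
Reactants: 3 methyl 5-formyl-2,4-dihydroxy-3,6-dimethylbenzoate
Product: 4 methyl 2,4-bis(benzyloxy)-5-formyl-3,6-dimethylbenzoate
Conditions: BnBr (2.5 equiv), K2CO3, DMF, 60 °C
Reagents that add atoms: benzyl bromide, BrCc1ccccc1
Why: Williamson etherification; both hydroxyls are hydrogen-bonded to a neighbouring carbonyl, hence carbonate in warm DMF with excess halide, while the di-ortho-substituted methyl ester is not at risk.

Step 3
Reactants: 4 methyl 2,4-bis(benzyloxy)-5-formyl-3,6-dimethylbenzoate
Product: 6 methyl 2,4-bis(benzyloxy)-5-hydroxy-3,6-dimethylbenzoate, via aryl formate 5 (not isolated)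
Conditions: mCPBA, CH2Cl2, 0 → 25 °C; then K2CO3, MeOH, 25 °C
Reagents that add atoms: 3-chloroperoxybenzoic acid, OOC(=O)c1cccc(Cl)c1
Why: Baeyer–Villiger (Dakin-type) oxidation; the electron-rich aryl group, with benzyloxy groups ortho and para to the formyl carbon, migrates to oxygen to give formate 5. Methanolysis then frees the phenol, and any exchange at the hindered methyl ester in methanol is degenerate.

Step 4
Reactants: 7 malonyl dichloride (two molecules)
Product: 8 6-chloro-4-hydroxy-2-oxo-2H-pyran-3-carbonyl chloride
Conditions: neat, 25 °C, 5 d, under N2 (HCl vented)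
Reagents that add atoms: malonyl dichloride (second molecule of 7), O=C(Cl)CC(Cl)=O
Why: Known self-condensation of malonyl dichloride: the methylene carbon of one molecule is acylated by an acyl chloride of the second, and the enol oxygen of the far chlorocarbonyl group of the new chain closes onto one of the two geminal acyl chlorides. Two molecules of 7 therefore give 8 and two molecules of HCl.

Step 5
Reactants: 8 6-chloro-4-hydroxy-2-oxo-2H-pyran-3-carbonyl chloride
Product: 10 6-chloro-4-hydroxy-2H-pyran-2-one, via pyranone-3-carboxylic acid 9 (not isolated)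
Conditions: H2O (1.2 equiv), 1,4-dioxane, 25 °C; then 90 °C
Reagents that add atoms: none
Why: The acyl chloride hydrolyses much faster than the vinylogous C6–Cl of the acidic hydroxypyranone; acid 9 is a cyclic β-keto acid equivalent and decarboxylates on warming.

Step 6
Reactants: 10 6-chloro-4-hydroxy-2H-pyran-2-one
Product: 11 3,6-dichloro-4-hydroxy-2H-pyran-2-one
Conditions: SO2Cl2 (1.05 equiv), CH2Cl2–1,4-dioxane, 0 → 25 °C
Reagents that add atoms: sulfuryl chloride, O=S(=O)(Cl)Cl
Why: Electrophilic chlorination of a 4-hydroxy-2-pyranone at C3, the carbon between lactone carbonyl and enol carbon, as with 4-hydroxy-6-methyl-2-pyranone; C5 is deactivated by the adjacent C6–Cl and one equivalent of reagent avoids dichlorination.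

Step 7
Reactants: 11 3,6-dichloro-4-hydroxy-2H-pyran-2-one
Product: 12 4-(benzyloxy)-3,6-dichloro-2H-pyran-2-one
Conditions: PPh3, DIAD, THF, 0 °C; then BnOH and 11, 0 → 25 °C
Reagents that add atoms: benzyl alcohol, OCc1ccccc1
Why: Mitsunobu alkylation of the acidic 4-hydroxypyranone (a vinylogous carboxylic acid), which on this class gives the 4-alkoxy-2-pyranone and not the 2-alkoxy-4-pyranone. The neutral medium spares the C6–Cl bond, and the betaine is preformed so that free PPh3 does not meet the chloropyranone.

Step 8
Reactants: 12 4-(benzyloxy)-3,6-dichloro-2H-pyran-2-one; 6 methyl 2,4-bis(benzyloxy)-5-hydroxy-3,6-dimethylbenzoate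
Product: 13 methyl 2,4-bis(benzyloxy)-5-{[4-(benzyloxy)-3-chloro-2-oxo-2H-pyran-6-yl]oxy}-3,6-dimethylbenzoate
Conditions: Cs2CO3, MeCN, 0 → 25 °C
Reagents that add atoms: none
Why: Addition–elimination at a vinylogous acid chloride; the phenoxide of 6 adds to C6 (1,6-addition to the pyranone carbonyl) and chloride leaves. C2 is a vinylogous carbonate carbon deactivated by the 4-benzyloxy group, C4 would have to expel benzyloxide and C3–Cl is not activated, so C6 should be the only productive site; it has no flanking substituent on the pyranone side, which lets the di-ortho-substituted phenoxide in.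

Step 9
Reactants: 14 but-2-ynoic acid
Product: 15 benzyl but-2-ynoate
Conditions: BnBr, KHCO3, DMF, 25 °C
Reagents that add atoms: benzyl bromide, BrCc1ccccc1
Why: SN2 alkylation of the carboxylate under bicarbonate, mild enough not to isomerize the ynoate to an allenoate.

Step 10
Reactants: 13 methyl 2,4-bis(benzyloxy)-5-{[4-(benzyloxy)-3-chloro-2-oxo-2H-pyran-6-yl]oxy}-3,6-dimethylbenzoate; 15 benzyl but-2-ynoate
Product: 17 benzyl 4-(benzyloxy)-2-[2,4-bis(benzyloxy)-5-(methoxycarbonyl)-3,6-dimethylphenoxy]-5-chloro-6-methylbenzoate, via bridged lactone 16 (not isolated)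
Conditions: 15 (8 equiv), BHT (cat.), o-dichlorobenzene, 180 °C, sealed tube
Reagents that add atoms: none
Why: The pyranone diene C3=C4–C5=C6 of 13 adds to the triple bond of 15 in a thermal Diels–Alder reaction of normal electron demand, giving the 2-oxabicyclo[2.2.2]octa-5,7-dien-3-one 16, which loses CO2 (the O1–C2 bridge) by retro-[4+2] to the benzene 17. The closest known reaction type is the cycloaddition–decarboxylation of 4-alkoxy- and 6-alkoxy-2-pyranones with acetylenic esters to benzoates and phthalates. Ring B closes by a concerted suprafacial [4+2] cycloaddition that forms C4'–C5' and C6'–C1', and the cycloreversion makes it aromatic. Product 17 has no stereocentre; the two bridgehead centres of 16 are fixed relative to each other by the bicycle and vanish on aromatization. The step needs one orientation of the unsymmetrical alkyne: the 4-benzyloxy group and the 6-aryloxy/ring-oxygen pair both push electron density to C3, which therefore carries the largest HOMO coefficient and pairs with the β-carbon of the ynoate, the site of the largest LUMO coefficient. This places the methyl next to chlorine and the ester next to the aryloxy carbon. Excess 15 and a radical inhibitor compensate for the modest dienophile and for the HOMO-lowering 3-chloro group. The benzyl ester and ethers are chosen because they do not fragment at this temperature, as a tert-butyl ester would.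

Step 11
Reactants: 17 benzyl 4-(benzyloxy)-2-[2,4-bis(benzyloxy)-5-(methoxycarbonyl)-3,6-dimethylphenoxy]-5-chloro-6-methylbenzoate
Product: 19 benzyl 4-(benzyloxy)-2-[2,4-bis(benzyloxy)-5-(methoxycarbonyl)-3,6-dimethylphenoxy]-5-chloro-3-formyl-6-methylbenzoate, via α-chloro ether 18 (not isolated)
Conditions: Cl2CHOMe, TiCl4, CH2Cl2, −78 → 0 °C; then H2O
Reagents that add atoms: dichloromethyl methyl ether, COC(Cl)Cl; water, O
Why: Rieche formylation; C2' is the only aromatic C–H on rings A and B, lies ortho to two ether oxygens and para to the C5' methyl, and the electrophile is small, while the benzyl phenyl rings are far less activated. Any benzyl ether that TiCl4 removes is of no consequence, because step 12 removes them all.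

Step 12
Reactants: 19 benzyl 4-(benzyloxy)-2-[2,4-bis(benzyloxy)-5-(methoxycarbonyl)-3,6-dimethylphenoxy]-5-chloro-3-formyl-6-methylbenzoate
Product: 20 5-chloro-2-[2,4-dihydroxy-5-(methoxycarbonyl)-3,6-dimethylphenoxy]-3-formyl-4-hydroxy-6-methylbenzoic acid (CNP0210944.0)
Conditions: BCl3, pentamethylbenzene, CH2Cl2, −78 → 0 °C; then H2O
Reagents that add atoms: none
Why: Lewis-acid debenzylation with Friedel–Crafts capture of the benzyl cation by pentamethylbenzene; the three aryl benzyl ethers cleave at low temperature and the benzyl ester on warming to 0 °C. No hydrogen is used, so the C–Cl bond and the aldehyde remain, and a methyl ester is not cleaved by BCl3 at or below 0 °C in the time needed.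

## Compound list

1 | atraric acid (methyl 2,4-dihydroxy-3,6-dimethylbenzoate) | COC(=O)c1c(C)cc(O)c(C)c1O | starting material
2 | methyl 5-[chloro(methoxy)methyl]-2,4-dihydroxy-3,6-dimethylbenzoate (racemic, transient) | COC(=O)c1c(C)c(C(Cl)OC)c(O)c(C)c1O | intermediate
3 | methyl 5-formyl-2,4-dihydroxy-3,6-dimethylbenzoate | COC(=O)c1c(C)c(C=O)c(O)c(C)c1O | intermediate
4 | methyl 2,4-bis(benzyloxy)-5-formyl-3,6-dimethylbenzoate | COC(=O)c1c(C)c(C=O)c(OCc2ccccc2)c(C)c1OCc1ccccc1 | intermediate
5 | methyl 2,4-bis(benzyloxy)-5-(formyloxy)-3,6-dimethylbenzoate | COC(=O)c1c(C)c(OC=O)c(OCc2ccccc2)c(C)c1OCc1ccccc1 | intermediate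
6 | methyl 2,4-bis(benzyloxy)-5-hydroxy-3,6-dimethylbenzoate | COC(=O)c1c(C)c(O)c(OCc2ccccc2)c(C)c1OCc1ccccc1 | intermediate
7 | malonyl dichloride | O=C(Cl)CC(Cl)=O | starting material
8 | 6-chloro-4-hydroxy-2-oxo-2H-pyran-3-carbonyl chloride | O=C(Cl)c1c(O)cc(Cl)oc1=O | intermediate
9 | 6-chloro-4-hydroxy-2-oxo-2H-pyran-3-carboxylic acid | O=C(O)c1c(O)cc(Cl)oc1=O | intermediate
10 | 6-chloro-4-hydroxy-2H-pyran-2-one | O=c1cc(O)cc(Cl)o1 | intermediate
11 | 3,6-dichloro-4-hydroxy-2H-pyran-2-one | O=c1oc(Cl)cc(O)c1Cl | intermediate
12 | 4-(benzyloxy)-3,6-dichloro-2H-pyran-2-one | O=c1oc(Cl)cc(OCc2ccccc2)c1Cl | intermediate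
13 | methyl 2,4-bis(benzyloxy)-5-{[4-(benzyloxy)-3-chloro-2-oxo-2H-pyran-6-yl]oxy}-3,6-dimethylbenzoate | COC(=O)c1c(C)c(Oc2cc(OCc3ccccc3)c(Cl)c(=O)o2)c(OCc2ccccc2)c(C)c1OCc1ccccc1 | intermediate
14 | but-2-ynoic acid | CC#CC(=O)O | starting material
15 | benzyl but-2-ynoate | CC#CC(=O)OCc1ccccc1 | intermediate
16 | benzyl 8-(benzyloxy)-1-[2,4-bis(benzyloxy)-5-(methoxycarbonyl)-3,6-dimethylphenoxy]-4-chloro-5-methyl-3-oxo-2-oxabicyclo[2.2.2]octa-5,7-diene-6-carboxylate (racemic, one enantiomer drawn; the bridgehead pair is fixed by the bicycle) | O=C1O[C@]2(Oc3c(C)c(C(=O)OC)c(OCc4ccccc4)c(C)c3OCc3ccccc3)C=C(OCc3ccccc3)[C@@]1(Cl)C(C)=C2C(=O)OCc1ccccc1 | intermediate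
17 | benzyl 4-(benzyloxy)-2-[2,4-bis(benzyloxy)-5-(methoxycarbonyl)-3,6-dimethylphenoxy]-5-chloro-6-methylbenzoate | COC(=O)c1c(C)c(Oc2cc(OCc3ccccc3)c(Cl)c(C)c2C(=O)OCc2ccccc2)c(OCc2ccccc2)c(C)c1OCc1ccccc1 | intermediate
18 | benzyl 4-(benzyloxy)-2-[2,4-bis(benzyloxy)-5-(methoxycarbonyl)-3,6-dimethylphenoxy]-5-chloro-3-[chloro(methoxy)methyl]-6-methylbenzoate (racemic, transient) | COC(=O)c1c(C)c(Oc2c(C(Cl)OC)c(OCc3ccccc3)c(Cl)c(C)c2C(=O)OCc2ccccc2)c(OCc2ccccc2)c(C)c1OCc1ccccc1 | intermediate
19 | benzyl 4-(benzyloxy)-2-[2,4-bis(benzyloxy)-5-(methoxycarbonyl)-3,6-dimethylphenoxy]-5-chloro-3-formyl-6-methylbenzoate | COC(=O)c1c(C)c(Oc2c(C=O)c(OCc3ccccc3)c(Cl)c(C)c2C(=O)OCc2ccccc2)c(OCc2ccccc2)c(C)c1OCc1ccccc1 | intermediate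
20 | 5-chloro-2-[2,4-dihydroxy-5-(methoxycarbonyl)-3,6-dimethylphenoxy]-3-formyl-4-hydroxy-6-methylbenzoic acid (CNP0210944.0) | COC(=O)c1c(C)c(Oc2c(C=O)c(O)c(Cl)c(C)c2C(=O)O)c(O)c(C)c1O | target

## Step count and least certain steps

Total: 12 steps from 1, 7 and 14. Longest linear sequence: 8 steps (steps 4, 5, 6, 7, 8, 10, 11 and 12, from 7 to 20).

**Step 10 (key step).** The most likely failure is that cycloaddition is too slow: both diene termini are fully substituted, C3 carries a HOMO-lowering chlorine, and the dienophile is a β-methylated ynoate. Thermal breakdown of the ketene-acetal-like C6–O-aryl unit or of the benzyl groups could then outrun ring formation. The steric contact between the methyl-bearing alkyne carbon and C3–Cl could also erode the orientation. The fallback sets out from 13 and returns at 17, using a dienophile of the same polarization but much lower LUMO. Compound 13 is heated with commercial but-2-ynal in toluene at 110–130 °C. The bridged lactone F1 should lose CO2 to the ring B benzaldehyde F2, a 4-(benzyloxy)-5-chloro-6-methyl-2-aryloxybenzaldehyde. Oxidation with NaClO2, NaH2PO4 and 2-methylbut-2-ene gives the benzoic acid F3, and BnBr with K2CO3 in DMF gives 17.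

**Step 8.** The hindered phenoxide may attack the lactone carbonyl C2 instead of C6, which would open the ring and could reclose to an isomeric pyranone, or it may simply react too slowly at a pyranone deactivated by the 4-benzyloxy donor. The fallback sets out from 6 and returns at 13. It makes the C6–O bond as an ester bond and closes the pyranone around it. Phenol 6 is heated with Meldrum's acid in toluene at 100 °C to give the aryl hydrogen malonate F4. Coupling with a second Meldrum's acid (DCC, DMAP, CH2Cl2) gives the acyl Meldrum's acid F5. Thermolysis in toluene at 110 °C releases acetone and CO2 and the acylketene F6, whose enol form should close by six-electron oxa-electrocyclization through the aryl ester carbonyl oxygen onto the ketene carbon to give the 6-aryloxy-4-hydroxypyranone F7. SO2Cl2 then chlorinates C3, between lactone carbonyl and enol, to give the 3-chloro-4-hydroxypyranone F8. The competing position here is C5, which the aryloxy group activates, so this chlorination is the weak point of the fallback. Mitsunobu benzylation as in step 7 gives 13.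

**Step 11.** The Friedel–Crafts attack must occur between two ether oxygens on a ring that also carries an ester and a chlorine. If it is slow, TiCl4 has time to strip benzyl ethers by chelation and the material is spread over several partly deprotected species. The fallback sets out from 17 and returns at 19. It uses a smaller, stronger electrophile and then builds the aldehyde carbon by cross-coupling. NBS in MeCN in the dark brominates the only free position to give the C2' aryl bromide F9. Potassium vinyltrifluoroborate with PdCl2(dppf) and Cs2CO3 in THF–H2O at 80 °C gives the C2' vinyl arene F10 without touching the C–Cl bond. Lemieux–Johnson cleavage (OsO4 cat., NaIO4, 2,6-lutidine, dioxane–H2O) gives 19.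

**Step 12.** Warming far enough to cleave the benzyl ester may let BCl3 also cleave the ring A methyl ester through its boron chelate with the neighbouring phenoxide, or engage the activated salicylaldehyde. The fallback sets out from 17 and returns at 20. It removes the benzyl groups before the aldehyde exists and formylates last. Hydrogenolysis of 17 (H2 at 1 atm, Pd/C, EtOAc, no base, stopped after four equivalents so that the C–Cl bond is kept) gives the des-formyl triol acid F11. A Duff reaction (hexamethylenetetramine, CF3CO2H, 80 °C; then aq. HCl) delivers the formyl group ortho to the C3' hydroxyl, where C2' is the only open position, and gives 20.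

## Further compounds

F1 | step 10 | 8-(benzyloxy)-1-[2,4-bis(benzyloxy)-5-(methoxycarbonyl)-3,6-dimethylphenoxy]-4-chloro-5-methyl-3-oxo-2-oxabicyclo[2.2.2]octa-5,7-diene-6-carbaldehyde (racemic, one enantiomer drawn) | O=C1O[C@]2(Oc3c(C)c(C(=O)OC)c(OCc4ccccc4)c(C)c3OCc3ccccc3)C=C(OCc3ccccc3)[C@@]1(Cl)C(C)=C2C=O
F2 | step 10 | methyl 2,4-bis(benzyloxy)-5-[5-(benzyloxy)-4-chloro-2-formyl-3-methylphenoxy]-3,6-dimethylbenzoate | COC(=O)c1c(C)c(Oc2cc(OCc3ccccc3)c(Cl)c(C)c2C=O)c(OCc2ccccc2)c(C)c1OCc1ccccc1
F3 | step 10 | 4-(benzyloxy)-2-[2,4-bis(benzyloxy)-5-(methoxycarbonyl)-3,6-dimethylphenoxy]-5-chloro-6-methylbenzoic acid | COC(=O)c1c(C)c(Oc2cc(OCc3ccccc3)c(Cl)c(C)c2C(=O)O)c(OCc2ccccc2)c(C)c1OCc1ccccc1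
F4 | step 8 | 3-[2,4-bis(benzyloxy)-5-(methoxycarbonyl)-3,6-dimethylphenoxy]-3-oxopropanoic acid | COC(=O)c1c(C)c(OC(=O)CC(=O)O)c(OCc2ccccc2)c(C)c1OCc1ccccc1
F5 | step 8 | methyl 2,4-bis(benzyloxy)-5-{[3-(2,2-dimethyl-4,6-dioxo-1,3-dioxan-5-ylidene)-3-hydroxypropanoyl]oxy}-3,6-dimethylbenzoate | COC(=O)c1c(C)c(OC(=O)CC(O)=C2C(=O)OC(C)(C)OC2=O)c(OCc2ccccc2)c(C)c1OCc1ccccc1
F6 | step 8 | methyl 2,4-bis(benzyloxy)-5-[(3,5-dioxopent-4-enoyl)oxy]-3,6-dimethylbenzoate (acylketene, transient) | COC(=O)c1c(C)c(OC(=O)CC(=O)C=C=O)c(OCc2ccccc2)c(C)c1OCc1ccccc1
F7 | step 8 | methyl 2,4-bis(benzyloxy)-5-[(4-hydroxy-2-oxo-2H-pyran-6-yl)oxy]-3,6-dimethylbenzoate | COC(=O)c1c(C)c(Oc2cc(O)cc(=O)o2)c(OCc2ccccc2)c(C)c1OCc1ccccc1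
F8 | step 8 | methyl 2,4-bis(benzyloxy)-5-[(3-chloro-4-hydroxy-2-oxo-2H-pyran-6-yl)oxy]-3,6-dimethylbenzoate | COC(=O)c1c(C)c(Oc2cc(O)c(Cl)c(=O)o2)c(OCc2ccccc2)c(C)c1OCc1ccccc1
F9 | step 11 | benzyl 4-(benzyloxy)-2-[2,4-bis(benzyloxy)-5-(methoxycarbonyl)-3,6-dimethylphenoxy]-3-bromo-5-chloro-6-methylbenzoate | COC(=O)c1c(C)c(Oc2c(Br)c(OCc3ccccc3)c(Cl)c(C)c2C(=O)OCc2ccccc2)c(OCc2ccccc2)c(C)c1OCc1ccccc1
F10 | step 11 | benzyl 4-(benzyloxy)-2-[2,4-bis(benzyloxy)-5-(methoxycarbonyl)-3,6-dimethylphenoxy]-5-chloro-3-ethenyl-6-methylbenzoate | COC(=O)c1c(C)c(Oc2c(C=C)c(OCc3ccccc3)c(Cl)c(C)c2C(=O)OCc2ccccc2)c(OCc2ccccc2)c(C)c1OCc1ccccc1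
F11 | step 12 | 5-chloro-2-[2,4-dihydroxy-5-(methoxycarbonyl)-3,6-dimethylphenoxy]-4-hydroxy-6-methylbenzoic acid | COC(=O)c1c(C)c(Oc2cc(O)c(Cl)c(C)c2C(=O)O)c(O)c(C)c1O
A1 | alternative 1 | methyl 3-[5-(benzyloxy)-2-(tert-butoxycarbonyl)-4-chloro-3-methylphenoxy]-4-hydroxy-2,5-dimethyl-6-[(triisopropylsilyl)oxy]benzoate | COC(=O)c1c(C)c(Oc2cc(OCc3ccccc3)c(Cl)c(C)c2C(=O)OC(C)(C)C)c(O)c(C)c1O[Si](C(C)C)(C(C)C)C(C)C
A2 | alternative 2 | tert-butyl 2-[2,4-bis(benzyloxy)-5-(methoxycarbonyl)-3,6-dimethylphenoxy]-4-hydroxy-6-methylbenzoate | COC(=O)c1c(C)c(Oc2cc(O)cc(C)c2C(=O)OC(C)(C)C)c(OCc2ccccc2)c(C)c1OCc1ccccc1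
A3 | alternative 3 | methyl 3-[5-(benzyloxy)-2-(tert-butoxycarbonyl)-4-chloro-3-methylphenoxy]-4,6-dihydroxy-2,5-dimethylbenzoate | COC(=O)c1c(C)c(Oc2cc(OCc3ccccc3)c(Cl)c(C)c2C(=O)OC(C)(C)C)c(O)c(C)c1O
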